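## Retrosynthetic overview

1. The last bond formed is the lactone C11–O bond: a carboxylate, released in the flask from a 9-fluorenylmethyl (Fm) ester, adds 5-exo-dig and anti across the C11≡C12 alkyne of a C37 seco-ester. This closes the butenolide and sets the Z-ylidene geometry.
2. The seco-ester comes from Fm (E)-2,3-dibromoacrylate (from propiolic acid) by Sonogashira coupling of a polyenyne at C10–C11 and Stille coupling of an epoxy-vinylstannane at C8–C9.
3. The polyenyne comes from mono-Sonogashira coupling of an acetoxy enol triflate with a symmetric C14 tetraene-diyne, itself made by double Horner–Wadsworth–Emmons olefination of glyoxal.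
4. The epoxy half comes from the same enol triflate: hydroxymethylation, Sharpless epoxidation (a second C–O step, setting C5 and C6), oxidation, alkyne homologation.
5. Ring order: both carbocycles are bought as (4R,6R)-actinol, the oxirane is made in step 7, the butenolide in step 14.

Assumption: (4R,6R)-actinol is bought as the single enantiomer; locants in the comments follow carotenoid numbering of the target (C6 is the epoxide carbon carrying the side chain; C9, C10, C11 are the α, β, γ carbons of the butenolide).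

## Route

Step 1
Reactants: 1 (4R,6R)-4-hydroxy-2,2,6-trimethylcyclohexan-1-one
Product: 2 (1R,5R)-3,3,5-trimethyl-4-oxocyclohexyl acetate
Conditions: Ac2O, pyridine, DMAP (cat.), CH2Cl2, 0 °C → rt
Reagents that add atoms: acetic anhydride, CC(=O)OC(C)=O
Why: DMAP-catalysed O-acylation of the only hydroxyl; no bond to the carbinol stereocentre is broken, so the (R) configuration that becomes C3′ of the target is kept.

Step 2
Reactants: 2 (1R,5R)-3,3,5-trimethyl-4-oxocyclohexyl acetate
Product: 3 (1R)-3,5,5-trimethyl-4-{[(trifluoromethyl)sulfonyl]oxy}cyclohex-3-en-1-yl acetate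
Conditions: Tf2O (1.3 equiv), 2,6-di-tert-butyl-4-methylpyridine (1.5 equiv), ClCH2CH2Cl, 0 → 60 °C
Reagents that add atoms: trifluoromethanesulfonic anhydride, FC(F)(F)S(=O)(=O)OS(=O)(=O)C(F)(F)F
Why: Stang enol triflate synthesis; the ketone has a single α-hydrogen, so only the tetrasubstituted enol triflate can form, and the electrophilic conditions with a non-nucleophilic base spare the acetate (the methyl-bearing stereocentre is erased on purpose).

Step 3
Reactants: 4 (2E)-3-methylpent-2-en-4-yn-1-ol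
Product: 6 diethyl [(2E)-3-methylpent-2-en-4-yn-1-yl]phosphonate, via allylic iodide 5 (not isolated)
Conditions: P(OEt)3 (3 equiv), ZnI2 (1.5 equiv), THF, reflux
Reagents that add atoms: triethyl phosphite, CCOP(OCC)OCC
Why: ZnI2-mediated direct Michaelis–Arbuzov phosphonylation of a primary allylic alcohol; phosphorus attacks the unhindered primary terminus, so the (E)-enyne geometry is carried over.

Step 4
Reactants: 6 diethyl [(2E)-3-methylpent-2-en-4-yn-1-yl]phosphonate (2.2 equiv), 7 1,4-dioxane-2,3-diol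
Product: 10 (3E,5E,7E,9E)-3,10-dimethyldodeca-3,5,7,9-tetraene-1,11-diyne, via glyoxal 8 (not isolated), via dienynal 9 (not isolated)
Conditions: KOtBu (4.5 equiv), THF, −20 °C → rt, dark
Reagents that add atoms: none
Why: Double Horner–Wadsworth–Emmons olefination on glyoxal released from its dioxanediol adduct by alkoxide; allylic phosphonate anions give the E-disubstituted alkenes, and because no iodine or light equilibration is used the two (E)-enyne bonds are not scrambled.

Step 5
Reactants: 3 (1R)-3,5,5-trimethyl-4-{[(trifluoromethyl)sulfonyl]oxy}cyclohex-3-en-1-yl acetate, 10 (3E,5E,7E,9E)-3,10-dimethyldodeca-3,5,7,9-tetraene-1,11-diyne (3 equiv)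
Product: 11 (1R)-4-[(3E,5E,7E,9E)-3,10-dimethyldodeca-3,5,7,9-tetraene-1,11-diyn-1-yl]-3,5,5-trimethylcyclohex-3-en-1-yl acetate
Conditions: Pd(PPh3)4 (5 mol%), CuI (10 mol%), Et3N, DMF, 45 °C, degassed, dark; excess 10 recovered
Reagents that add atoms: none
Why: Sonogashira coupling at one of two equivalent terminal alkynes; the threefold excess of the symmetric diyne makes mono-coupling dominant (statistical desymmetrisation) and the remote (R) centre is untouched.

Step 6
Reactants: 3 (1R)-3,5,5-trimethyl-4-{[(trifluoromethyl)sulfonyl]oxy}cyclohex-3-en-1-yl acetate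
Product: 12 (1R)-4-(hydroxymethyl)-3,5,5-trimethylcyclohex-3-en-1-yl acetate
Conditions: Bu3SnCH2OH (1.5 equiv), Pd(PPh3)4 (10 mol%), LiCl (3 equiv), 1,4-dioxane, 95 °C
Reagents that add atoms: (tributylstannyl)methanol, CCCC[Sn](CCCC)(CCCC)CO
Why: Migita–Kosugi–Stille hydroxymethylation of a vinyl triflate (chloride assists transmetalation) gives the allylic alcohol needed for directed epoxidation in one step with the acetate intact.

Step 7
Reactants: 12 (1R)-4-(hydroxymethyl)-3,5,5-trimethylcyclohex-3-en-1-yl acetate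
Product: 13 (1R,3S,6R)-6-(hydroxymethyl)-1,5,5-trimethyl-7-oxabicyclo[4.1.0]heptan-3-yl acetate
Conditions: Ti(OiPr)4 (20 mol%), D-(−)-diisopropyl tartrate (24 mol%), tBuOOH (2 equiv, decane), 4 Å MS, CH2Cl2, −20 °C
Reagents that add atoms: tert-butyl hydroperoxide, CC(C)(C)OO
Why: Sharpless asymmetric epoxidation; with the hydroxymethyl group drawn at the lower right the D-(−)-tartrate catalyst delivers oxygen to the alkene face opposite the acetoxy group (reagent control matched with the substrate's steric bias), setting the two epoxide carbons that become (5R,6S) in the target.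

Step 8
Reactants: 13 (1R,3S,6R)-6-(hydroxymethyl)-1,5,5-trimethyl-7-oxabicyclo[4.1.0]heptan-3-yl acetate
Product: 14 (1R,3S,6S)-6-formyl-1,5,5-trimethyl-7-oxabicyclo[4.1.0]heptan-3-yl acetate
Conditions: Dess–Martin periodinane, NaHCO3, CH2Cl2, 0 °C → rt
Reagents that add atoms: none
Why: Buffered Dess–Martin oxidation of the primary alcohol; the aldehyde sits on a quaternary epoxide carbon and cannot enolise, so nothing epimerises (the descriptor at that carbon changes only through substituent priorities).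

Step 9
Reactants: 14 (1R,3S,6S)-6-formyl-1,5,5-trimethyl-7-oxabicyclo[4.1.0]heptan-3-yl acetate
Product: 16 (1R,3S,6R)-6-ethynyl-1,5,5-trimethyl-7-oxabicyclo[4.1.0]heptan-3-ol, via alkynyl acetate 15 (not isolated)
Conditions: dimethyl (1-diazo-2-oxopropyl)phosphonate (1.5 equiv), K2CO3 (3 equiv), MeOH, 0 °C → rt
Reagents that add atoms: Ohira–Bestmann reagent (dimethyl (1-diazo-2-oxopropyl)phosphonate), COP(=O)(OC)C(=[N+]=[N-])C(C)=O
Why: Seyferth–Gilbert homologation in the Ohira–Bestmann variant converts the non-enolisable aldehyde into the terminal alkyne, and the same K2CO3/MeOH medium methanolyses the acetate, so the free C3 hydroxyl of the target is unmasked without an extra step.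

Step 10
Reactants: 17 prop-2-ynoic acid
Product: 18 (2E)-2,3-dibromoprop-2-enoic acid
Conditions: Br2 (1.05 equiv), CHCl3, 0 °C → rt, dark; recrystallise
Reagents that add atoms: bromine, BrBr
Why: Electrophilic anti-addition of bromine to the alkyne gives the E-dibromide, in which the β-bromine is cis to the carboxyl group, the geometry later required for ring closure.

Step 11
Reactants: 18 (2E)-2,3-dibromoprop-2-enoic acid, 19 (9H-fluoren-9-yl)methanol
Product: 20 (9H-fluoren-9-yl)methyl (2E)-2,3-dibromoprop-2-enoate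
Conditions: DCC (1.1 equiv), DMAP (5 mol%), CH2Cl2, 0 °C
Reagents that add atoms: none
Why: Steglich esterification; the Fm ester masks the acid through two palladium couplings and can later be opened by base-induced β-elimination, which the acetate of the target tolerates whereas saponification would not.

Step 12
Reactants: 20 (9H-fluoren-9-yl)methyl (2E)-2,3-dibromoprop-2-enoate, 11 (1R)-4-[(3E,5E,7E,9E)-3,10-dimethyldodeca-3,5,7,9-tetraene-1,11-diyn-1-yl]-3,5,5-trimethylcyclohex-3-en-1-yl acetate
Product: 21 (9H-fluoren-9-yl)methyl (2E,6E,8E,10E,12E)-15-[(4R)-4-acetoxy-2,6,6-trimethylcyclohex-1-en-1-yl]-2-bromo-6,13-dimethylpentadeca-2,6,8,10,12-pentaene-4,14-diynoate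
Conditions: Pd(PPh3)4 (5 mol%), CuI (10 mol%), iPr2NEt (2 equiv), THF, rt, dark
Reagents that add atoms: none
Why: Sonogashira coupling; in (E)-2,3-dibromoacrylates the β-C–Br bond undergoes oxidative addition first, coupling proceeds with retention so the alkyne ends cis to the ester, and the hindered tertiary amine leaves the Fm ester and acetate alone.

Step 13
Reactants: 16 (1R,3S,6R)-6-ethynyl-1,5,5-trimethyl-7-oxabicyclo[4.1.0]heptan-3-ol (1.3 equiv), 21 (9H-fluoren-9-yl)methyl (2E,6E,8E,10E,12E)-15-[(4R)-4-acetoxy-2,6,6-trimethylcyclohex-1-en-1-yl]-2-bromo-6,13-dimethylpentadeca-2,6,8,10,12-pentaene-4,14-diynoate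
Product: 23 (9H-fluoren-9-yl)methyl (2Z,6E,8E,10E,12E)-15-[(4R)-4-acetoxy-2,6,6-trimethylcyclohex-1-en-1-yl]-2-{(E)-2-[(1S,4S,6R)-4-hydroxy-2,2,6-trimethyl-7-oxabicyclo[4.1.0]heptan-1-yl]ethenyl}-6,13-dimethylpentadeca-2,6,8,10,12-pentaene-4,14-diynoate, via vinylstannane 22 (not isolated)
Conditions: 16, Bu3SnH (1.35 equiv), PdCl2(PPh3)2 (3 mol%), THF, 0 °C; then 21, Pd2(dba)3 (5 mol%), AsPh3 (40 mol%), THF, 50 °C, dark
Reagents that add atoms: none
Why: One-pot palladium-catalysed syn-hydrostannation (tin goes to the terminal carbon because the other alkyne carbon is flanked by the quaternary epoxide carbon, giving the E-vinylstannane) followed by Stille coupling at the α-C–Br bond with retention at both partners, under base-free conditions that preserve the Fm ester, acetate and epoxide.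

Step 14
Reactants: 23 (9H-fluoren-9-yl)methyl (2Z,6E,8E,10E,12E)-15-[(4R)-4-acetoxy-2,6,6-trimethylcyclohex-1-en-1-yl]-2-{(E)-2-[(1S,4S,6R)-4-hydroxy-2,2,6-trimethyl-7-oxabicyclo[4.1.0]heptan-1-yl]ethenyl}-6,13-dimethylpentadeca-2,6,8,10,12-pentaene-4,14-diynoate
Product: 25 pyrrhoxanthin (target), via seco-acid 24 (not isolated)
Conditions: AgOAc (10 mol%), DBU (20 mol%), MeCN/CH2Cl2 (1:1), rt, dark, argon
Reagents that add atoms: none
Why: Proposed new method: base/silver co-catalysed eliminative cycloisomerisation of an Fm (Z)-2-en-4-ynoate, in which DBU removes the acidic fluorenyl 9-H so the ester fragments (E1cB) to dibenzofulvene and the DBU-H+ carboxylate 24, monovalent silver π-activates the C11≡C12 alkyne held cis to that carboxylate, oxygen attacks C11 5-exo-dig anti to silver, and DBU-H+ protonates the vinylsilver with retention so the chain at C12 ends cis to the ring oxygen (Z) while both catalysts turn over without any stoichiometric reagent; the closest known reactions are the silver-catalysed 5-exo lactonisation of free (Z)-2-en-4-ynoic acids, the AgOAc/DBU anti-selective carboxylative cyclisation of propargylic alcohols with CO2, and amine-induced cleavage of Fm esters.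

## Compound list

1 | (4R,6R)-4-hydroxy-2,2,6-trimethylcyclohexan-1-one ((4R,6R)-actinol) | C[C@@H]1C[C@@H](O)CC(C)(C)C1=O | starting material
2 | (1R,5R)-3,3,5-trimethyl-4-oxocyclohexyl acetate | C[C@@H]1C[C@@H](OC(C)=O)CC(C)(C)C1=O | intermediate
3 | (1R)-3,5,5-trimethyl-4-{[(trifluoromethyl)sulfonyl]oxy}cyclohex-3-en-1-yl acetate | CC(=O)O[C@@H]1CC(C)=C(OS(=O)(=O)C(F)(F)F)C(C)(C)C1 | intermediate
4 | (2E)-3-methylpent-2-en-4-yn-1-ol | C#C/C(C)=C/CO | starting material
5 | (3E)-5-iodo-3-methylpent-3-en-1-yne | C#C/C(C)=C/CI | intermediate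
6 | diethyl [(2E)-3-methylpent-2-en-4-yn-1-yl]phosphonate | C#C/C(C)=C/CP(=O)(OCC)OCC | intermediate
7 | 1,4-dioxane-2,3-diol (glyoxal–ethylene glycol adduct) | OC1OCCOC1O | starting material
8 | glyoxal (ethanedial) | O=CC=O | intermediate
9 | (2E,4E)-5-methylhepta-2,4-dien-6-ynal | C#C/C(C)=C/C=C/C=O | intermediate
10 | (3E,5E,7E,9E)-3,10-dimethyldodeca-3,5,7,9-tetraene-1,11-diyne | C#C/C(C)=C/C=C/C=C/C=C(C)/C#C | intermediate
11 | (1R)-4-[(3E,5E,7E,9E)-3,10-dimethyldodeca-3,5,7,9-tetraene-1,11-diyn-1-yl]-3,5,5-trimethylcyclohex-3-en-1-yl acetate | CC(=O)O[C@@H]1CC(C)=C(C#C/C(C)=C/C=C/C=C/C=C(C)/C#C)C(C)(C)C1 | intermediate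
12 | (1R)-4-(hydroxymethyl)-3,5,5-trimethylcyclohex-3-en-1-yl acetate | CC(=O)O[C@@H]1CC(C)=C(CO)C(C)(C)C1 | intermediate
13 | (1R,3S,6R)-6-(hydroxymethyl)-1,5,5-trimethyl-7-oxabicyclo[4.1.0]heptan-3-yl acetate (epoxide anti to the acetoxy group) | OC[C@@]12O[C@]1(C)C[C@@H](OC(C)=O)CC2(C)C | intermediate
14 | (1R,3S,6S)-6-formyl-1,5,5-trimethyl-7-oxabicyclo[4.1.0]heptan-3-yl acetate | O=C[C@@]12O[C@]1(C)C[C@@H](OC(C)=O)CC2(C)C | intermediate
15 | (1R,3S,6R)-6-ethynyl-1,5,5-trimethyl-7-oxabicyclo[4.1.0]heptan-3-yl acetate | C#C[C@@]12O[C@]1(C)C[C@@H](OC(C)=O)CC2(C)C | intermediate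
16 | (1R,3S,6R)-6-ethynyl-1,5,5-trimethyl-7-oxabicyclo[4.1.0]heptan-3-ol | C#C[C@@]12O[C@]1(C)C[C@@H](O)CC2(C)C | intermediate
17 | prop-2-ynoic acid (propiolic acid) | C#CC(=O)O | starting material
18 | (2E)-2,3-dibromoprop-2-enoic acid | Br/C=C(/Br)C(=O)O | intermediate
19 | (9H-fluoren-9-yl)methanol | OCC1c2ccccc2-c2ccccc12 | starting material
20 | (9H-fluoren-9-yl)methyl (2E)-2,3-dibromoprop-2-enoate | Br/C=C(/Br)C(=O)OCC1c2ccccc2-c2ccccc12 | intermediate
21 | (9H-fluoren-9-yl)methyl (2E,6E,8E,10E,12E)-15-[(4R)-4-acetoxy-2,6,6-trimethylcyclohex-1-en-1-yl]-2-bromo-6,13-dimethylpentadeca-2,6,8,10,12-pentaene-4,14-diynoate | CC(=O)O[C@@H]1CC(C)=C(C#C/C(C)=C/C=C/C=C/C=C(C)/C#C/C=C(/Br)C(=O)OCC2c3ccccc3-c3ccccc23)C(C)(C)C1 | intermediate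
22 | tributyl{(E)-2-[(1S,4S,6R)-4-hydroxy-2,2,6-trimethyl-7-oxabicyclo[4.1.0]heptan-1-yl]ethenyl}stannane | CCCC[Sn](CCCC)(CCCC)/C=C/[C@@]12O[C@]1(C)C[C@@H](O)CC2(C)C | intermediate
23 | (9H-fluoren-9-yl)methyl (2Z,6E,8E,10E,12E)-15-[(4R)-4-acetoxy-2,6,6-trimethylcyclohex-1-en-1-yl]-2-{(E)-2-[(1S,4S,6R)-4-hydroxy-2,2,6-trimethyl-7-oxabicyclo[4.1.0]heptan-1-yl]ethenyl}-6,13-dimethylpentadeca-2,6,8,10,12-pentaene-4,14-diynoate | CC(=O)O[C@@H]1CC(C)=C(C#C/C(C)=C/C=C/C=C/C=C(C)/C#C/C=C(/C=C/[C@@]23O[C@]2(C)C[C@@H](O)CC3(C)C)C(=O)OCC2c3ccccc3-c3ccccc23)C(C)(C)C1 | intermediate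
24 | (2Z,6E,8E,10E,12E)-15-[(4R)-4-acetoxy-2,6,6-trimethylcyclohex-1-en-1-yl]-2-{(E)-2-[(1S,4S,6R)-4-hydroxy-2,2,6-trimethyl-7-oxabicyclo[4.1.0]heptan-1-yl]ethenyl}-6,13-dimethylpentadeca-2,6,8,10,12-pentaene-4,14-diynoic acid | CC(=O)O[C@@H]1CC(C)=C(C#C/C(C)=C/C=C/C=C/C=C(C)/C#C/C=C(/C=C/[C@@]23O[C@]2(C)C[C@@H](O)CC3(C)C)C(=O)O)C(C)(C)C1 | intermediate
25 | pyrrhoxanthin: (1R)-4-{(3E,5E,7E,9E,11Z)-11-[4-{(E)-2-[(1S,4S,6R)-4-hydroxy-2,2,6-trimethyl-7-oxabicyclo[4.1.0]heptan-1-yl]ethenyl}-5-oxofuran-2(5H)-ylidene]-3,10-dimethylundeca-3,5,7,9-tetraen-1-yn-1-yl}-3,5,5-trimethylcyclohex-3-en-1-yl acetate | CC(=O)O[C@@H]1CC(C)=C(C#C/C(C)=C/C=C/C=C/C=C(C)/C=C2C=C(/C=C/[C@@]34O[C@]3(C)C[C@@H](O)CC4(C)C)C(=O)O/2)C(C)(C)C1 | target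

## Step count and risks

Total step count: 14. Longest linear sequence: 8 steps (1 → 2 → 3 → 12 → 13 → 14 → 16 → 23 → 25, that is steps 1, 2, 6, 7, 8, 9, 13, 14).

The three steps most likely to fail:

Step 14 (the proposed new ring closure). Possible failures are 6-endo closure to the isomeric 2-pyranone, a sluggish fragmentation of the Fm ester at low DBU loading, or base-induced damage to the polyene. The fallback uses only known chemistry and forms the lactone before the last coupling. It sets out from polyenyne 11 and acid 18: the known palladium/copper tandem Sonogashira coupling–5-exo-dig lactonisation of β-haloacrylic acids with terminal alkynes (PdCl2(PPh3)2, CuI, Et3N, MeCN, rt; any uncyclised enynoic acid is closed with catalytic AgNO3) gives the 3-bromo-5-ylidenebutenolide F1. Stille coupling of F1 with vinylstannane 22 (made from 16 as in step 13; Pd2(dba)3, AsPh3, THF, 50 °C) then gives the target, so the fallback comes back to the route at 25.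

Step 13 (one-pot hydrostannation/Stille). Zerovalent palladium may open the propargylic epoxide of 16 before hydrostannation, or residual tin hydride may reduce the bromide 21. The fallback avoids the alkyne altogether and sets out from aldehyde 14: Hodgson's chromium-mediated stannyl olefination (CrCl2, Bu3SnCHBr2, LiI, THF/DMF, rt) converts the aldehyde directly into the (E)-vinylstannane acetate F2. Methanolysis (K2CO3, MeOH, 0 °C) gives 22, now isolated, and a separate Stille coupling with 21 (Pd2(dba)3, AsPh3, THF, 50 °C) comes back to the route at 23.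

Step 6 (hydroxymethylation of a tetrasubstituted, doubly flanked vinyl triflate). Transmetalation of the sp3 stannane may be too slow, giving reduction or butyl transfer. The fallback introduces the carbon by carbonylation instead and sets out from triflate 3: palladium-catalysed formylation (Pd(PPh3)4, CO 1 atm, slow addition of Bu3SnH, THF, 50 °C) gives the enal F3. Luche reduction (NaBH4, CeCl3·7H2O, MeOH, 0 °C) of F3 comes back to the route at 12.

## Further compounds

F1 | step 14 | (1R)-4-{(3E,5E,7E,9E,11Z)-11-[4-bromo-5-oxofuran-2(5H)-ylidene]-3,10-dimethylundeca-3,5,7,9-tetraen-1-yn-1-yl}-3,5,5-trimethylcyclohex-3-en-1-yl acetate | CC(=O)O[C@@H]1CC(C)=C(C#C/C(C)=C/C=C/C=C/C=C(C)/C=C2C=C(Br)C(=O)O/2)C(C)(C)C1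
F2 | step 13 | (1R,3S,6S)-1,5,5-trimethyl-6-[(E)-2-(tributylstannyl)ethenyl]-7-oxabicyclo[4.1.0]heptan-3-yl acetate | CCCC[Sn](CCCC)(CCCC)/C=C/[C@@]12O[C@]1(C)C[C@@H](OC(C)=O)CC2(C)C
F3 | step 6 | (1R)-4-formyl-3,5,5-trimethylcyclohex-3-en-1-yl acetate | CC(=O)O[C@@H]1CC(C)=C(C=O)C(C)(C)C1
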